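The missing part of the charge outgrows the target: at 8.00 min the south-west run reads 10.5% of target, while 76.7% stands in neither column.

- south-west: starting material 1 M; second substrate 2 M; gas 200 mM (held); the very flask that is asked about, followed so far
- flask: starting material 1.0 M; second substrate 2.00 M; gas 200 mM (held); time 12 min

south-west run (percent of the starting material charged)

| time / min | target / % | starting material / % |
|---|---|---|
| 0.500 | 21.4 | 73.9 |
| 1.33 | 27.1 | 52.8 |
| 2.50 | 22.7 | 36.5 |
| 4.00 | 17.1 | 24.7 |
| 6.00 | 12.9 | 17.2 |
| 8.00 | 10.5 | 12.8 |

(readings scatter by 0.3 percentage points)

- target taken out counts as made
- the numbers in the tables scatter by 0.3 percentage points (one standard deviation)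
- at the start none of the gas is in solution
- additions bring no volume worth counting

- amber: change nothing and wait 12 min more
- ochre: at 12 min take out 90% of the target then present, then wait 12 min
- red: at 12 min add starting material, 50.0% of the amount charged, then wait 12 min

- target, in percent of the starting material first charged, at 12 min
- what to do for the largest gain in target; "none" if nothing gains more than 2 percentage points (amber / ochre / red / none)
- target present, with what was taken out counted in, in percent of the starting material first charged, after ochre
- target present, with what was taken out counted in, in percent of the starting material first charged, after red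

**Where does the target go?** Into a store the table doesn't show. Between 0.500 min and 1.33 min the gap goes from 4.70% to 20.1%, still less than the target, so I read its growth as forward flow. Divided by the mean target, that gives kf = 0.765 min⁻¹.

**Is the store a dead end?** No. At 6.00 min the gap stands at 69.9%, and up to 8.00 min it grows 0.0340 min⁻¹ of the charge per minute. Yet kf on the target there pushes more, 0.0895 min⁻¹. The difference comes back, so kr = 0.0757 min⁻¹.

**How fast does the store answer?** Its relaxation half-life, ln(2)/(kf + kr), is 0.824 min. The wait of 12 min is far longer. So the target can return to its balance share, 9.01% of what has left the starting material.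

**Then what does taking out bring?** Here is my reckoning. With the starting material as read at 8.00 min, I put the target at 12 min near 7.85%. Ochre then totals 14.3%, a gain of 6.4 percentage points. Red spreads its addition over starting material, target and store, a gain of 4.1 points. I choose ochre, whose gain is larger than red's.

The forecast differs: now 7%, best red, ochre 8.5%, red 14.3%, with a gas step “gated by slow dissolution”.

The flask gives now 8.91%, best ochre, ochre 15.7%, red 12.8%.

    target ⇌ isomer of the product (K = 9.90, k = 0.0130 s⁻¹)
    second substrate + coupling partner ⇌ second product (K = 3.20 M⁻¹, k = 0.0270 M⁻¹ s⁻¹)
    starting material + coupling partner ⇌ target (K = 4.80 M⁻¹, k = 0.0650 M⁻¹ s⁻¹)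
    gas ⇌ coupling partner, rate k4*(csat - [coupling partner]) (kL = 2.00 s⁻¹)

The store is the isomer of the product, and ochre's 15.7% stands against the forecast's 8.5% and my 14.3%, after 14.6 relaxation half-lives. The neighbour flask, same amounts, is read at 5.0 min, 6.07 half-lives from its start. Its target is 14.5% and its isomer 65.2%. With kf and kr, that puts the net flow into the isomer at 0.0616 min⁻¹ of the charge per minute. Between 4.00 min and 6.00 min the south-west gap grew 0.0585 min⁻¹ of the charge per minute.

The numbers in the tables were computed with made-up constants.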